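Its constants were drawn at random within sensible limits; the run is a simulation.

The easy step comes first: starting material goes one way to intermediate, and the intermediate then shares itself out among the isomers.

| flask | starting material | remark | time |
|---|---|---|---|
| west | 1.0 M | a single well-mixed tank run continuously and read at steady state, 20.0 h in it on average |  |
| south-east | 1.0 M | everything together in a closed stirred flask, run for 2.0 h | 2.0 h |
| north-west | 1.0 M | a single well-mixed tank run continuously and read at steady state, 2.0 h in it on average |  |

    starting material → intermediate (k1 = 1.1 × 10⁻⁴ s⁻¹)
    intermediate ⇌ target (K2 = 0.70, k2 = 0.0016 s⁻¹)
    intermediate ⇌ isomer of the product A (K3 = 3.9, k3 = 2.9 × 10⁻⁵ s⁻¹)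
    2 starting material → homo dimer (k4 = 1.1 × 10⁻⁷ M⁻¹ s⁻¹)
    target ⇌ isomer of the product B (K5 = 0.34, k5 = 2.8 × 10⁻⁴ s⁻¹)

- percentages count the starting material that a species holds: one homo dimer counts as two
- a doubled species enters its step squared and goes two at a time
- the stated concentrations are those of everything mixed, before any reaction; amounts are the same in each set-up
- run time (south-east): 2.0 h

* the set-up with the highest share of target in all that became target or isomer of the product A or isomer of the product B, at the outlet or at the end ("none" if the first two lie within 2 percentage points) (west / south-east / north-west / none)
* share of target in all that became target or isomer of the product A or isomer of the product B, at the outlet or at the end, west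
* share of target in all that became target or isomer of the product A or isomer of the product B, at the outlet or at the end, south-east
* share of target in all that became target or isomer of the product A or isomer of the product B, at the outlet or at the end, north-west

Homo dimer can be set aside: its loss per unit of starting material at the full charge, 2.20 × 10⁻⁷ s⁻¹, is far smaller than the 1.1 × 10⁻⁴ s⁻¹ of step 1.

Draw the target's share against time in the closed south-east flask. It opens at 98.2%, the forward constant of step 2 over those of steps 2 and 3 together, for isomer of the product A forms beside target from the first moment, though more slowly. Step 5 then pulls the share down, with a half-time near 0.174 h with both directions counted, towards a first knee near 74.6%.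

From there the slope belongs to one concentration, the intermediate: isomer of the product A grows at 0.1 h⁻¹ times it, slowly beside step 2. So follow the isomer ratio, isomer of the product A over intermediate, both as fractions of the charge. With steps 2 and 5 at balance, the share is 0.70 divided by the isomer ratio plus 0.938. This is the tipping ratio, the isomer ratio at which isomer of the product A equals target and isomer of the product B together.

Early on, the isomer ratio is 0.1 h⁻¹ times the mean age of the converted charge. At 2.0 h, 0.547 of the charge has converted, with mean age 1.13 h. The ratio is then 0.118, below the tipping ratio, and the reckoned share is 66.3%. At this slope the crossing comes at a mean age of 8.98 h, longer than the run. The curve's last level, with the ratio at 3.9, is 14.5%.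

In a tank the average stay replaces the mean age, with the way back taken off. The north-west tank, 2.0 h on average, reaches 0.198 and 61.6%; the west tank, 20.0 h on average, reaches 1.36 and 30.5%.

The forecast names south-east, with 30.4% west, 67.2% south-east and 62.6% north-west, holding that the share turns on “how much slowly forming isomer A has built up”. For south-east it stands 0.90 percentage points above the reckoning here.

The simulation gives south-east as best, with 30.4% west, 67.3% south-east and 62.6% north-west. The west outlet holds isomer of the product A at 36.7% of the charge and intermediate at 27.0%, an isomer ratio of 1.36, past the tipping ratio, and the rule returns 30.5% from those readings. The south-east answer, read backwards, gives a ratio of 0.102. The undoing of target into intermediate is the main reason the west tank lies low: without it the west share of 30.4% becomes 74.1%.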